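# Proposed synthesis of (3S,4R)-3-(2,5-dihydroxy-3,4-dimethoxyphenyl)-6,7,8-trimethoxychroman-4-ol (15)

## The problem

The target is a 3,4-trans isoflavan-4-ol, (3S,4R): a chroman (rings A and C) with a hydroxyl at C4 and, at C3, a 2,5-dihydroxy-3,4-dimethoxyphenyl ring B. The C4 carbinol is benzylic to a ring with O1 ortho and the C7 methoxy para to C4a, so it ionises with traces of acid; the cation is trapped by the 2'-hydroxyl to give a cis-fused pterocarpan or loses H3 to give an isoflav-3-ene, and hydrogenolysis cleaves the same C–O bond. C3 epimerises under base whenever C4 is a ketone or ring B is a quinone, and catalytic reductions of 3-substituted chromanones with dynamic resolution give the cis pair, not the trans pair. The two centers are therefore best set together, under reagent control, before either neighbouring pi-system exists. Ring B is an air-sensitive hydroquinone whose two free hydroxyls must be told apart from two methoxy groups, while ring A carries the same 1,2,3,4-tetraoxygenation, so neither oxidative demethylation nor acid- or hydrogen-labile phenol protection can be used safely at the end. The feature that opens a way out lies in ring B: the run C2'(OH)–C3'(OMe)–C4'(OMe)–C5'(OH) is the four-carbon, four-oxygen skeleton of dimethyl squarate, and the remaining pair, C1' (bonded to C3) and C6' (bearing H), is a terminal alkyne. Ring B can therefore be grown last, from a 3-ethynylchroman and squarate, arriving as a quinone that has no 2'-hydroxyl and needs no protecting group. What remains is a trans-3-ethynylchroman-4-ol, whose C3–C4 bond and both centers can come from one catalytic anti-selective allylation of an aryl aldehyde.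

## Retrosynthesis

**15 ⇒ 14 ⇒ 13.** No skeletal bond is cut. The two ring B O–H bonds are removed (hydroquinone 15 to quinone 14) and the C4 hydroxyl is masked as its triethylsilyl ether (13). Unlike any protected hydroquinone, the quinone has no phenol that could attack C4 and is not air-sensitive. The forward steps need only buffered fluoride and a neutral two-electron reduction as the last operation.

**13 ⇒ 7 + 8.** Ring B is taken apart at C1'–C2' and C5'–C6', and the C2'–C5' bond of a cyclobutene is restored. This gives the terminal alkyne 7 and dimethyl squarate 8, joined in the forward direction through lithium acetylide 9, carbinol 10, ketene 11 and diradical 12. The neighbouring cut, C3–C1', would need a pre-made pentasubstituted arene with two protected phenols and would turn C3 into a center to be made by arylation. Cutting inside ring B leaves C3 as an sp3 bystander. All six ring B substituents are placed by connectivity from a symmetrical C4 diester and a C2 handle. The forward reaction must give a single addition to 8, six-membered rather than five-membered closure, and no epimerisation at C3.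

**7 ⇒ 6 ⇒ 5.** The terminal alkyne carbon (the future C6') is removed to give aldehyde 6, which comes from the vinyl compound 5 by loss of one carbon. A terminal alkyne would not survive the copper and iridium steps that come earlier, and vinyl is exactly the group the stereo-defining step delivers. The forward steps need alkene cleavage beside an electron-rich arene and a one-carbon homologation that avoids beta-elimination of the C4 oxygen.

**5 ⇒ 4 ⇒ 3.** After removal of the silyl group, the aryl C8a–O1 bond of ring C is cut, giving the acyclic bromo diol 3. The alternative cut, O1–C2 (phenol alkylation), would need a free or protected phenol in the aldehyde; the aryl bromide is commercial and inert in the step before. The forward reaction must engage only the primary hydroxyl, which geometry ensures.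

**3 ⇒ 1 + 2.** The C3–C4 bond is cut, and both stereocenters arise in its formation. The alternatives are worse: closing C4–C4a by adding an aryl nucleophile to an alpha-chiral aldehyde invites racemisation, and an auxiliary aldol costs redox and cleavage steps. The precursors are the commercial aldehyde 1 and vinyl ethylene carbonate 2. The forward reaction must be anti-selective with absolute control from the catalyst; the hydroxymethyl arm becomes C2 and the vinyl arm becomes C1'/C6'.

## Roads not taken

**Alternative 1:** the most obvious plan, an isoflavone-type assembly with ring B brought in as a 2,5-bis(benzyloxy)-3,4-dimethoxyphenyl unit. Isoflavanone A1 would be reduced by asymmetric transfer hydrogenation with dynamic kinetic resolution at C3 (Noyori-type RuCl(p-cymene)(TsDPEN), HCO2H/Et3N). That reduction gives the cis alcohol A2, so C4 must then be inverted at a carbinol that ionises readily. The benzyl groups must leave either by hydrogenolysis, next to a C4–O bond that is itself hydrogenolysed, or by acid, next to a 2'-hydroxyl that closes the pterocarpan. The chosen plan makes the trans pair directly and never carries a protected ring B.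

**Alternative 2:** cut C3–H and C4–O, by asymmetric hydroboration–oxidation of the bis-silylated isoflav-3-ene A3 with monoisopinocampheylborane. Syn addition would give the trans alcohol directly. However, both alkene carbons are benzylic and the donor ring A draws boron toward C3, so regiocontrol is uncertain. Enantioselection by a stoichiometric terpene borane on a trisubstituted diaryl alkene is unreliable. A3 must also be built over several steps with ring B pre-formed and protected. The chosen plan sets both centers catalytically on a simple aldehyde and builds ring B unprotected.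

**Alternative 3:** cut C3–C1' and use the quinone as electrophile. Chromene A4 and quinone A5 would combine in a formal (3+2) cycloaddition under a chiral tetravalent titanium Lewis acid (TiCl2(OiPr)2 with a tartrate-derived diol) to give pterocarpan A6, a temporary furan ring. Oxidation of its para-alkoxyphenol (PhI(OAc)2, aqueous MeCN) would open it to quinone alcohol A7. This is the shortest route, but the ring fusion forces C3–aryl and C4–O cis, and the oxidative opening breaks the aryl–O bond, so the C4 oxygen keeps its configuration. A7 is therefore the cis diastereomer, and correcting it needs an inversion at the ionisable C4 beside a quinone. The chosen plan reaches the trans isomer without inversion.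

Key step: step 6

## Route

Assumption: the SMILES is read as (3S,4R), the 3,4-trans isomer; the SEGPHOS antipode in step 1 is the one that gives the (1R,2S) diol (both are commercial), to be confirmed on compound 3.

**Step 1**
Reactants: 1 2-bromo-3,4,5-trimethoxybenzaldehyde; 2 4-ethenyl-1,3-dioxolan-2-one (vinyl ethylene carbonate, racemic)
Product: 3 (1R,2S)-1-(2-bromo-3,4,5-trimethoxyphenyl)-2-ethenylpropane-1,3-diol
Conditions: [Ir(cod)Cl]2 (2.5 mol %), SEGPHOS (5 mol %, antipode chosen for the (1R,2S) diol), 4-cyano-3-nitrobenzoic acid (10 mol %), K3PO4 (cat.), i-PrOH (2 equiv), THF, 60–90 °C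
Reagents that add atoms: none
Why: Iridium-catalysed transfer-hydrogenative carbonyl (hydroxymethyl)allylation: ionisation and decarboxylation of 2 give a hydroxymethyl-substituted allyliridium that adds to the aldehyde through its substituted terminus in a closed chair transition state, so the (E)-sigma-allyl gives the anti (1R,2S) pair. The chiral bisphosphine on iridium sets the absolute sense of both centers at once; the aryl bromide is inert to this catalyst and isopropanol is the terminal reductant.

**Step 2**
Reactants: 3 (1R,2S)-1-(2-bromo-3,4,5-trimethoxyphenyl)-2-ethenylpropane-1,3-diol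
Product: 4 (3S,4R)-3-ethenyl-6,7,8-trimethoxy-3,4-dihydro-2H-chromen-4-ol
Conditions: CuI (10 mol %), 3,4,7,8-tetramethyl-1,10-phenanthroline (20 mol %), Cs2CO3 (2 equiv), toluene, 110 °C
Reagents that add atoms: none
Why: Intramolecular Ullmann-type C–O coupling: only the primary alkoxide can reach the C–Br carbon through a six-membered ring, since the secondary benzylic hydroxyl would have to close a four-membered ring. No bond to either stereocenter is touched, so the anti diol becomes the 3,4-trans chroman.

**Step 3**
Reactants: 4 (3S,4R)-3-ethenyl-6,7,8-trimethoxy-3,4-dihydro-2H-chromen-4-ol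
Product: 5 triethyl{[(3S,4R)-3-ethenyl-6,7,8-trimethoxy-3,4-dihydro-2H-chromen-4-yl]oxy}silane
Conditions: Et3SiCl, imidazole, DMF, 0 °C to 20 °C
Reagents that add atoms: triethylsilyl chloride, CC[Si](Cl)(CC)CC
Why: Standard silylation of the secondary benzylic alcohol. The triethylsilyl ether prevents dehydration of the beta-hydroxy aldehyde that would otherwise form in step 4, and it tolerates carbonate base, organolithium and heat.

**Step 4**
Reactants: 5 triethyl{[(3S,4R)-3-ethenyl-6,7,8-trimethoxy-3,4-dihydro-2H-chromen-4-yl]oxy}silane
Product: 6 (3S,4R)-6,7,8-trimethoxy-4-(triethylsilyloxy)-3,4-dihydro-2H-chromene-3-carbaldehyde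
Conditions: OsO4 (2 mol %), NaIO4 (4 equiv), 2,6-lutidine (2 equiv), 1,4-dioxane/H2O 3:1, 20 °C; crude aldehyde used at once
Reagents that add atoms: osmium tetroxide, O=[Os](=O)(=O)=O; sodium periodate, [Na+].[O-]I(=O)(=O)=O
Why: Lemieux–Johnson oxidative cleavage of the only alkene in the molecule; the lutidine buffer protects the alpha-stereocenter and the silyl ether. The arene is not attacked by OsO4 under these conditions.

**Step 5**
Reactants: 6 (3S,4R)-6,7,8-trimethoxy-4-(triethylsilyloxy)-3,4-dihydro-2H-chromene-3-carbaldehyde
Product: 7 triethyl{[(3S,4R)-3-ethynyl-6,7,8-trimethoxy-3,4-dihydro-2H-chromen-4-yl]oxy}silane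
Conditions: dimethyl (1-diazo-2-oxopropyl)phosphonate, K2CO3, MeOH, 0 °C
Reagents that add atoms: dimethyl (1-diazo-2-oxopropyl)phosphonate, COP(=O)(OC)C(=[N+]=[N-])C(C)=O
Why: Seyferth–Gilbert homologation with the Ohira–Bestmann reagent converts the aldehyde into the terminal alkyne with one added carbon. The mild carbonate base at 0 °C is chosen so that homologation outruns beta-elimination of the silyloxy group and epimerisation at C3.

**Step 6**
Reactants: 7 triethyl{[(3S,4R)-3-ethynyl-6,7,8-trimethoxy-3,4-dihydro-2H-chromen-4-yl]oxy}silane; 8 3,4-dimethoxycyclobut-3-ene-1,2-dione (dimethyl squarate)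
Product: 13 2,3-dimethoxy-5-[(3S,4R)-6,7,8-trimethoxy-4-(triethylsilyloxy)-3,4-dihydro-2H-chromen-3-yl]cyclohexa-2,5-diene-1,4-dione, via lithium acetylide 9 (not isolated), via cyclobutenone carbinol 10 (not isolated), via enynyl ketene 11 (not isolated), via ring-closed diradical 12 (not isolated)
Conditions: n-BuLi (1.05 equiv), THF, −78 °C; then 8 (1.2 equiv), −78 °C; aq. NH4Cl; crude carbinol in degassed p-xylene (0.02 M), 138 °C
Reagents that add atoms: none
Why: Lithium acetylide 9 adds once to one carbonyl of the symmetrical dione 8 at −78 °C, giving carbinol 10 as a mixture of epimers at a center that is destroyed in the next event. On heating, 10 undergoes conrotatory 4π electrocyclic ring opening with the hydroxyl rotating outward, so the alkynyl group lies cis to the ketene arm in 11. Ring B closes by attack of the ketene carbon on the distal alkyne carbon (six-membered closure to the aryl sigma-radical/phenoxyl diradical 12), and transfer of the hydroxyl hydrogen to the sigma-radical carbon gives quinone 13. The closest known reaction type is the Moore rearrangement of 4-alkynyl-4-hydroxycyclobutenones to 1,4-benzoquinones. The selectivity needed is six- over five-membered closure (which would give an alkylidenecyclopentenedione); the alkyne terminus carries the sp3 carbon C3, which offers no radical stabilisation, and that favours the six-ring path. No stereocenter is created: C3 and C4 are sp3 spectators, C3 is alpha to no carbonyl until the quinone exists, and the medium is neutral and aprotic. The ring construction itself places methoxy at C3' and C4', oxygen at C2' and C5', hydrogen at C6' and the chroman at C1' with no phenol protection.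

**Step 7**
Reactants: 13 2,3-dimethoxy-5-[(3S,4R)-6,7,8-trimethoxy-4-(triethylsilyloxy)-3,4-dihydro-2H-chromen-3-yl]cyclohexa-2,5-diene-1,4-dione
Product: 14 5-[(3S,4R)-4-hydroxy-6,7,8-trimethoxy-3,4-dihydro-2H-chromen-3-yl]-2,3-dimethoxycyclohexa-2,5-diene-1,4-dione
Conditions: HF·pyridine, pyridine, THF, 0 °C
Reagents that add atoms: none
Why: Fluoride cleaves the Si–O bond under pyridine-buffered conditions, with no base strong enough to tautomerise the quinone through C3–H and no free strong acid to ionise C4. The stereocenters are not involved.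

**Step 8**
Reactants: 14 5-[(3S,4R)-4-hydroxy-6,7,8-trimethoxy-3,4-dihydro-2H-chromen-3-yl]-2,3-dimethoxycyclohexa-2,5-diene-1,4-dione
Product: 15 (3S,4R)-3-(2,5-dihydroxy-3,4-dimethoxyphenyl)-6,7,8-trimethoxy-3,4-dihydro-2H-chromen-4-ol
Conditions: Na2S2O4 (3 equiv), EtOAc/pH 7 phosphate buffer (degassed), 20 °C, argon; neutral work-up, no acidic silica
Reagents that add atoms: none
Why: Dithionite reduces the methoxy-substituted quinone to the hydroquinone by two electrons. Buffering at pH 7, exclusion of air and a neutral work-up keep C4 from ionising toward the pterocarpan and keep the hydroquinone from reoxidising; no bond to C3 or C4 is touched.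

## Compound list

1 | 2-bromo-3,4,5-trimethoxybenzaldehyde | COc1cc(C=O)c(Br)c(OC)c1OC | starting material
2 | 4-ethenyl-1,3-dioxolan-2-one (racemic) | C=CC1COC(=O)O1 | starting material
3 | (1R,2S)-1-(2-bromo-3,4,5-trimethoxyphenyl)-2-ethenylpropane-1,3-diol | COc1cc([C@H](O)[C@@H](C=C)CO)c(Br)c(OC)c1OC | intermediate
4 | (3S,4R)-3-ethenyl-6,7,8-trimethoxy-3,4-dihydro-2H-chromen-4-ol | COc1cc2c(c(OC)c1OC)OC[C@H](C=C)[C@H]2O | intermediate
5 | triethyl{[(3S,4R)-3-ethenyl-6,7,8-trimethoxy-3,4-dihydro-2H-chromen-4-yl]oxy}silane | COc1cc2c(c(OC)c1OC)OC[C@H](C=C)[C@H]2O[Si](CC)(CC)CC | intermediate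
6 | (3S,4R)-6,7,8-trimethoxy-4-(triethylsilyloxy)-3,4-dihydro-2H-chromene-3-carbaldehyde | COc1cc2c(c(OC)c1OC)OC[C@H](C=O)[C@H]2O[Si](CC)(CC)CC | intermediate
7 | triethyl{[(3S,4R)-3-ethynyl-6,7,8-trimethoxy-3,4-dihydro-2H-chromen-4-yl]oxy}silane | COc1cc2c(c(OC)c1OC)OC[C@H](C#C)[C@H]2O[Si](CC)(CC)CC | intermediate
8 | 3,4-dimethoxycyclobut-3-ene-1,2-dione (dimethyl squarate) | COC1=C(OC)C(=O)C1=O | starting material
9 | lithium acetylide of 7 | COc1cc2c(c(OC)c1OC)OC[C@H](C#C[Li])[C@H]2O[Si](CC)(CC)CC | intermediate
10 | 4-hydroxy-2,3-dimethoxy-4-{[(3S,4R)-6,7,8-trimethoxy-4-(triethylsilyloxy)-3,4-dihydro-2H-chromen-3-yl]ethynyl}cyclobut-2-en-1-one (both epimers at the carbinol carbon) | COc1cc2c(c(OC)c1OC)OC[C@H](C#CC3(O)C(OC)=C(OC)C3=O)[C@H]2O[Si](CC)(CC)CC | intermediate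
11 | 4-hydroxy-2,3-dimethoxy-6-[(3S,4R)-6,7,8-trimethoxy-4-(triethylsilyloxy)-3,4-dihydro-2H-chromen-3-yl]hexa-1,3-dien-5-yn-1-one (alkynyl cis to the ketene arm) | COc1cc2c(c(OC)c1OC)OC[C@H](C#C/C(O)=C(OC)\C(OC)=C=O)[C@H]2O[Si](CC)(CC)CC | intermediate
12 | 4-hydroxy-2,3-dimethoxy-6-[(3S,4R)-6,7,8-trimethoxy-4-(triethylsilyloxy)-3,4-dihydro-2H-chromen-3-yl]phenoxyl-5-yl diradical | COc1cc2c(c(OC)c1OC)OC[C@H](c1[c]c(O)c(OC)c(OC)c1[O])[C@H]2O[Si](CC)(CC)CC | intermediate
13 | 2,3-dimethoxy-5-[(3S,4R)-6,7,8-trimethoxy-4-(triethylsilyloxy)-3,4-dihydro-2H-chromen-3-yl]cyclohexa-2,5-diene-1,4-dione | COc1cc2c(c(OC)c1OC)OC[C@H](C1=CC(=O)C(OC)=C(OC)C1=O)[C@H]2O[Si](CC)(CC)CC | intermediate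
14 | 5-[(3S,4R)-4-hydroxy-6,7,8-trimethoxy-3,4-dihydro-2H-chromen-3-yl]-2,3-dimethoxycyclohexa-2,5-diene-1,4-dione | COc1cc2c(c(OC)c1OC)OC[C@H](C1=CC(=O)C(OC)=C(OC)C1=O)[C@H]2O | intermediate
15 | (3S,4R)-3-(2,5-dihydroxy-3,4-dimethoxyphenyl)-6,7,8-trimethoxy-3,4-dihydro-2H-chromen-4-ol | COc1cc2c(c(OC)c1OC)OC[C@H](c1cc(O)c(OC)c(OC)c1O)[C@H]2O | target

## Step count and risks

Total step count: 8. Longest linear sequence: 8 steps (from 1).

**Step 6 (key step).** What may go wrong: closure of the ketene onto the proximal alkyne carbon to a five-membered ring, hydrogen abstraction by the aryl sigma-radical from another site, or thermal loss of silanol from C4 at 138 °C followed by tautomerisation through C3–H. Fallback: a closed-shell variant at lower temperature. From 7, Markovnikov bromoboration (B-bromo-9-borabicyclo[3.3.1]nonane, CH2Cl2, 0 °C, then AcOH) should give the 2-bromoalkene F1. Bromine–lithium exchange (t-BuLi, −78 °C) and addition to 8 should give the 4-alkenyl carbinol F2. In toluene at 110 °C this should rearrange by ring opening, 6π electrocyclisation and tautomerisation, with no radical intermediate, to the silyl-protected hydroquinone F3. Buffered fluoride (TBAF/AcOH, THF, argon) then rejoins the route at 15.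

**Step 2.** What may go wrong: slow activation of the electron-rich, doubly ortho-substituted C–Br bond, so that protodebromination or intermolecular etherification takes over. Fallback: protect first, then use palladium. From 3, bis-silylation (Et3SiOTf, 2,6-lutidine) should give F4, and selective methanolysis of the primary silyl ether (PPTS, MeOH, 0 °C) should give F5. Intramolecular etherification with Pd(OAc)2, 2-(di-tert-butylphosphino)-1,1'-binaphthyl and Cs2CO3 in toluene at 80 °C, where the masked secondary oxygen can no longer bind palladium, rejoins the route at 5.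

**Step 1.** What may go wrong: low conversion or eroded diastereo- and enantioselectivity, because the aldehyde is electron-rich and flanked by bromine, or further dehydrogenation of the primary alcohol of the product. Fallback: an auxiliary-controlled aldol. From 1, the boron-mediated Evans syn-aldol of (R)-4-benzyl-3-[(E)-but-2-enoyl]oxazolidin-2-one (Bu2BOTf, Et3N, CH2Cl2, −78 °C; alpha-attack of the dienolate) should give F6. Its aldol-syn relationship is the anti relationship of 3. LiBH4 reduction rejoins the route at 3.

**Step 5.** What may go wrong: beta-elimination of triethylsilanol from the aldehyde to a conjugated 2H-chromene-3-carbaldehyde, or epimerisation at C3, in K2CO3/MeOH. Fallback: homologation without protic base. From 6, CBr4/PPh3 (CH2Cl2, 0 °C) should give the dibromoalkene F7. Two equivalents of n-BuLi at −78 °C (Corey–Fuchs) should generate lithium acetylide 9 directly; adding 8 to the same flask rejoins the route at 9.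

**Step 7.** What may go wrong: ionisation at C4, or tautomerisation of the quinone through C3–H with loss of configuration or of water, during desilylation. Fallback: remove the silyl group before ring B exists. From 7, TBAF should give the alkynol F8. Its dianion (n-BuLi, 2.1 equiv) with 8 should give the diol carbinol F9, and thermolysis in p-xylene rejoins the route at 14.

## Further compounds

F1 | step 6 | triethyl{[(3S,4R)-3-(1-bromoethenyl)-6,7,8-trimethoxy-3,4-dihydro-2H-chromen-4-yl]oxy}silane | COc1cc2c(c(OC)c1OC)OC[C@H](C(Br)=C)[C@H]2O[Si](CC)(CC)CC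
F2 | step 6 | 4-hydroxy-2,3-dimethoxy-4-{1-[(3S,4R)-6,7,8-trimethoxy-4-(triethylsilyloxy)-3,4-dihydro-2H-chromen-3-yl]ethenyl}cyclobut-2-en-1-one | COc1cc2c(c(OC)c1OC)OC[C@H](C(=C)C3(O)C(OC)=C(OC)C3=O)[C@H]2O[Si](CC)(CC)CC
F3 | step 6 | 2,3-dimethoxy-5-[(3S,4R)-6,7,8-trimethoxy-4-(triethylsilyloxy)-3,4-dihydro-2H-chromen-3-yl]benzene-1,4-diol | COc1cc2c(c(OC)c1OC)OC[C@H](c1cc(O)c(OC)c(OC)c1O)[C@H]2O[Si](CC)(CC)CC
F4 | step 2 | (1R,2S)-1-(2-bromo-3,4,5-trimethoxyphenyl)-2-ethenyl-1,3-bis(triethylsilyloxy)propane | COc1cc([C@H](O[Si](CC)(CC)CC)[C@@H](C=C)CO[Si](CC)(CC)CC)c(Br)c(OC)c1OC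
F5 | step 2 | (2S)-2-[(R)-(2-bromo-3,4,5-trimethoxyphenyl)(triethylsilyloxy)methyl]but-3-en-1-ol | COc1cc([C@H](O[Si](CC)(CC)CC)[C@@H](C=C)CO)c(Br)c(OC)c1OC
F6 | step 1 | (R)-4-benzyl-3-[(2R,3R)-3-(2-bromo-3,4,5-trimethoxyphenyl)-2-ethenyl-3-hydroxypropanoyl]oxazolidin-2-one | COc1cc([C@H](O)[C@@H](C=C)C(=O)N2[C@H](Cc3ccccc3)COC2=O)c(Br)c(OC)c1OC
F7 | step 5 | triethyl{[(3S,4R)-3-(2,2-dibromoethenyl)-6,7,8-trimethoxy-3,4-dihydro-2H-chromen-4-yl]oxy}silane | COc1cc2c(c(OC)c1OC)OC[C@H](C=C(Br)Br)[C@H]2O[Si](CC)(CC)CC
F8 | step 7 | (3S,4R)-3-ethynyl-6,7,8-trimethoxy-3,4-dihydro-2H-chromen-4-ol | COc1cc2c(c(OC)c1OC)OC[C@H](C#C)[C@H]2O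
F9 | step 7 | 4-hydroxy-4-{[(3S,4R)-4-hydroxy-6,7,8-trimethoxy-3,4-dihydro-2H-chromen-3-yl]ethynyl}-2,3-dimethoxycyclobut-2-en-1-one | COc1cc2c(c(OC)c1OC)OC[C@H](C#CC3(O)C(OC)=C(OC)C3=O)[C@H]2O
A1 | alternative 1 | 3-[2,5-bis(benzyloxy)-3,4-dimethoxyphenyl]-6,7,8-trimethoxychroman-4-one (racemic, C3 epimerisable) | COc1cc2c(c(OC)c1OC)OCC(c1cc(OCc3ccccc3)c(OC)c(OC)c1OCc1ccccc1)C2=O
A2 | alternative 1 | (3S,4S)-3-[2,5-bis(benzyloxy)-3,4-dimethoxyphenyl]-6,7,8-trimethoxychroman-4-ol (cis) | COc1cc2c(c(OC)c1OC)OC[C@H](c1cc(OCc3ccccc3)c(OC)c(OC)c1OCc1ccccc1)[C@@H]2O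
A3 | alternative 2 | 3-[2,5-bis(tert-butyldimethylsilyloxy)-3,4-dimethoxyphenyl]-6,7,8-trimethoxy-2H-chromene | COc1cc2c(c(OC)c1OC)OCC(c1cc(O[Si](C)(C)C(C)(C)C)c(OC)c(OC)c1O[Si](C)(C)C(C)(C)C)=C2
A4 | alternative 3 | 6,7,8-trimethoxy-2H-chromene | COc1cc2c(c(OC)c1OC)OCC=C2
A5 | alternative 3 | 2,3-dimethoxycyclohexa-2,5-diene-1,4-dione | COC1=C(OC)C(=O)C=CC1=O
A6 | alternative 3 | (6aS,11aS)-2,3,4,9,10-pentamethoxy-6a,11a-dihydro-6H-[1]benzofuro[3,2-c]chromen-8-ol (cis-fused pterocarpan) | COc1cc2c(c(OC)c1OC)OC[C@@H]1c3cc(O)c(OC)c(OC)c3O[C@H]21
A7 | alternative 3 | 5-[(3S,4S)-4-hydroxy-6,7,8-trimethoxy-3,4-dihydro-2H-chromen-3-yl]-2,3-dimethoxycyclohexa-2,5-diene-1,4-dione (cis) | COc1cc2c(c(OC)c1OC)OC[C@H](C1=CC(=O)C(OC)=C(OC)C1=O)[C@@H]2O
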